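Conventions used throughout: the oxane ring is numbered O1, C2 (aryl-bearing), C3, C4, C5, C6, and C7 is the exocyclic carbinol carbon. TBS = tert-butyldimethylsilyl; "4-(TBSO)phenyl" = 4-(tert-butyldimethylsilyloxy)phenyl.

## The problem

The target is an oxane with a 4-hydroxyphenyl group at C2, an (E)-3-(4-hydroxyphenyl)prop-2-enyl chain at C3 and a hydroxy(4-hydroxyphenyl)methyl group (C7) at C5; C4 and C6 are methylenes. The three ring substituents are all cis (2R,3S,5R), so one of them is axial in either chair. The arrangement is therefore not a thermodynamic sink and has to be set kinetically. C2 is the natural anchor, and C3 (adjacent) and C5 (1,4 to C2, so only reachable through a relay) can be controlled from it on the ring. C7 (R) lies outside the ring and is best left to a reagent. C3 and C5 each need a carbon substituent while C4 and C6 need none, so the four ring carbons must be chemically distinguished. The fragile parts are the three phenols, the E-4-hydroxystyrene and the two 4-hydroxybenzylic C–O bonds (C2–O1 and C7–OH), which ionise towards quinone-methide-type cations in acid and can open through the phenoxide in base. The phenols are therefore kept silylated until the last step, and Lewis acid is used only while C2 is flanked by a carbonyl group. The enabling feature is that O1, C2 and C3–C6 are an aryl(2-furyl)methanol at a higher oxidation level: oxidising the furan and reclosing the carbinol oxygen onto C6 gives C3 as a ketone, C4=C5 as an enone and C6 as a hemiacetal, one distinct handle for each position.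

## Retrosynthesis

**Side chain.** Target 23 is taken back to its tris-silyl ether 22. The first skeletal cut is the C(sp3)–C(sp2) bond between the methylene on C3 and the styrene, giving the exocyclic alkene 19 and the E-vinyl iodide 20, which are joined through alkylborane 21. Cutting the styrene C=C instead would need a homologated C3–CH2–CHO aldehyde several steps away from a ring ketone. Cutting C3–CH2 would need an alkylation with no obvious stereocontrol. The chosen cut lets one hydroboration set C3 and bring in the whole chain. The forward step must add boron from the face opposite the C2 aryl group and keep the E geometry. Iodide 20 is one step from aldehyde 11.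

**C7.** Carbinol 19 is cut at C7–H to ketone 18, and 18 is the unmasked form of dithiane 17. An exocyclic carbinol beside a ring stereocentre is unlikely to be controlled by the substrate, so the C–H bond is made by a chiral reductant. Keeping C7 as a dithiane until the C3 ketone has gone avoids a 1,4-diketone. The reduction must spare the alkene and must not epimerise C5.

**C3 methylene and C6.** Alkene 17 goes back to ketone 16 (C3=CH2), and 16 to methyl acetal 15 (C6–H). These two changes restore the pyranone pattern of a C3 ketone and a C6 acetal. The order is dictated by C2. C6 is deoxygenated while the ketone still deactivates the C2–O1 bond towards Lewis acid. The methylenation must be non-basic because C2–H is acidic and the 2,5-trans epimer is the more stable one.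

**C5–C7 bond.** Ketone 15 is cut at C5–C7 into enone acetal 10 and aryl dithiane 12 (through anion 13 and enolate 14). C5 is β to the C3 ketone, so conjugate addition of an aroyl anion equivalent is the natural disconnection. The C6 methoxy group, trans to the C2 aryl group, relays C2 to C5. The forward step must add 1,4, anti to the methoxy group, and must not deprotonate C2. Dithiane 12 is one step from 11.

**Ring.** Acetal 10 comes from lactol 9, and 9 is opened at O1–C6 and folded back (through enedione 8 and epoxide 7) into furyl carbinol 6. Other ring constructions (etherification at C2 or C6, Prins closure, hetero-Diels–Alder) must create stereocentres while they close the ring. This one creates none that matters and leaves three differentiated handles. The precursor has a single stereocentre. The forward step must oxidise the furan, not the arene, and leave C2 intact.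

**Carbinol.** Compound 6 is cut at the C2–aryl bond into bromide 1 and furfural 2, joined by a catalytic asymmetric aryl transfer through 3, 4 and 5. Resolving racemic 6 with a lipase was weighed and set aside: both carbinol substituents are flat aromatic groups of similar size, which lipases discriminate poorly, and half the material would be lost.

## Roads not taken

**Alternative 1:** The cut is C2–C3 and C5–C7 together, using the hidden C2 symmetry of the ArCH(O)–CH–CH2–CH–CH(O)Ar backbone. The bis-magnesium enolate of glutaryl bis-oxazolidinone A1 would add to two molecules of aldehyde 11 to give the bis-anti-aldol adduct A2 with all four stereocentres. This is the most stereo-economical road: one operation, an achiral five-carbon core, and ee amplified because two auxiliary-controlled events must both err to give the enantiomer. Because A2 is C2-symmetric, the first differentiating operation (closure of one carbinol oxygen onto the distal acyl group) cannot give regioisomers. In stereocentre count per step it is clearly better than the chosen plan, and it may be shorter overall.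

Its weak points:
- Magnesium-halide anti-aldols are sluggish with electron-rich aldehydes such as 11, and the adducts retro-aldolise easily; both aldol events must be complete and selective.
- The lactone carbon must later be reduced to the C6 methylene by ionic reduction while two electron-rich benzylic C–O bonds at C2 and C7 are exposed.
- The remaining acyl group still needs reduction and an sp3–sp2 coupling like the one used here.
- Two equivalents of auxiliary are consumed.

Against this, the chosen plan uses chirality once and catalytically, distinguishes the ring positions by oxidation level and not by desymmetrisation, and does its one Lewis-acidic deoxygenation while C2 is protected by the adjacent ketone and C7 is a dithiane.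

**Alternative 2:** The cut is O1–C6 and C5–C6, with C3 and C5 tied together in a cyclohexene. Acid would condense carbinol A3 with formaldehyde A4 to an oxocarbenium ion that the ring alkene captures, giving oxabicycle A5. Ozonolysis would then give dialdehyde A6, which carries C7 and the chain carbon. The bridged bicycle enforces the 3,5-cis relationship, and C6 arrives at the right oxidation level, so the acetal relay and its removal are not needed. That is a real advantage over the chosen plan.

Its weak points:
- A3 already needs two adjacent stereocentres set in an open chain.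
- The oxocarbenium ion sits on an ionisable benzylic ether, so the aryl group must be deactivated as an ester, which cannot survive the aryl organometallic needed later at C7.
- The secondary cation formed on cyclisation can eliminate in two directions.
- A6 has two aldehydes to tell apart, one of them α-branched and epimerisable, and C7 would come from an aryl addition with little facial bias.

The chosen plan is longer at C6 but never has to separate like functional groups or set C7 by substrate control.

**Alternative 3:** The cut is O1–C2 and C3–C4. Enal A7 (O1=C6–C5=C4) and Z-alkene A8 (C2=C3) would combine in an inverse-demand oxa-Diels–Alder reaction to give dihydropyran A9. It is the most convergent road: two aryl groups, the ring and the 2,3-cis relationship (from the Z geometry) in one step, which is better than the linear plan.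

Its weak points:
- α-Substituted acroleins are reluctant heterodienes towards styrenes.
- Lewis-acid activation with an electron-rich styrene tends to go stepwise through a benzylic cation, which loses the Z information.
- The face of the diene is controlled only by the acyclic C7 centre.
- C5 must afterwards be set by hydrogenating the C5=C6 enol ether, and A7 must first be made enantioenriched.

The chosen plan accepts more steps for a ring-forming reaction that is routine and for stereocentres that are each set on a chair.

Key step: step 2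

Assumption: (2S)-3-exo-morpholinoisoborneol [(−)-MIB] directs aryl transfer to the Si face of furfural, as it does alkyl transfer to aromatic aldehydes, which gives (S)-6; if the sense proves opposite, the enantiomeric ligand is used.

## Route

Step 1
Reactants: 1 (4-bromophenoxy)(tert-butyl)dimethylsilane; 2 furfural
Product: 6 (S)-[4-(TBSO)phenyl](furan-2-yl)methanol, via aryllithium 3 (not isolated), via arylzinc chloride 4 (not isolated), via aryl(butyl)zinc 5 (not isolated)
Conditions: n-BuLi, t-BuOMe, −78 °C; ZnCl2; n-BuLi; N,N,N',N'-tetraethylethylenediamine; then (−)-MIB (5 mol %), 2, toluene, 0 °C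
Reagents that add atoms: none
Why: Catalytic asymmetric arylation of an aldehyde with a mixed aryl(alkyl)zinc under amino-alcohol catalysis; the aryl group of 5 transfers in preference to butyl, the diamine sequesters LiCl that would promote racemic background addition, and the ligand-bound zinc species delivers the aryl group to the Si face of furfural, setting C2 as S.

Step 2
Reactants: 6 (S)-[4-(TBSO)phenyl](furan-2-yl)methanol
Product: 9 (2S)-6-hydroxy-2-[4-(TBSO)phenyl]-2H-pyran-3(6H)-one (anomeric mixture at C6), via furan 2,3-epoxide 7 (not isolated), via Z-enedione 8 (not isolated)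
Conditions: VO(acac)2 (5 mol %), t-BuOOH (decane), CH2Cl2, 0 °C to rt
Reagents that add atoms: tert-butyl hydroperoxide, CC(C)(C)OO
Why: Achmatowicz rearrangement of a furfuryl alcohol in its VO(acac)2/t-BuOOH variant. The carbinol binds vanadium and the peroxide oxygen is delivered to the adjacent furan C2=C3 bond to give epoxide 7, which opens with cleavage of the furan C–O bond to the Z-enedione 8. The carbinol oxygen then adds to the aldehyde carbon in a 6-exo-trig hemiacetalisation that forms O1–C6 and closes the pyranone ring. The only new stereocentre is the anomeric C6, which is not controlled here and is settled thermodynamically in step 3. C2 is retained because no bond to it is broken. The step needs chemoselectivity for the furan over the silyloxyarene, secured by hydroxyl-directed oxygen delivery and the much greater oxidisability of furan, and it needs neutral conditions so that the doubly activated carbinol does not ionise and the new α-aryl ketone does not enolise.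

Step 3
Reactants: 9 (2S)-6-hydroxy-2-[4-(TBSO)phenyl]-2H-pyran-3(6H)-one
Product: 10 (2S,6R)-6-methoxy-2-[4-(TBSO)phenyl]-2H-pyran-3(6H)-one (trans acetal)
Conditions: HC(OMe)3, BF3·OEt2 (cat.), Et2O, 0 °C
Reagents that add atoms: trimethyl orthoformate, COC(OC)OC
Why: Lewis-acid glycosidation of the lactol through the allylic oxocarbenium ion; under equilibrating conditions the methoxy group should settle axial (anomeric effect) and trans to the equatorial C2 aryl group, and the cis anomer is separated and re-equilibrated.

Step 4
Reactants: 11 4-(TBSO)benzaldehyde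
Product: 12 2-[4-(TBSO)phenyl]-1,3-dithiane
Conditions: HS(CH2)3SH, BF3·OEt2 (cat.), CH2Cl2, 0 °C
Reagents that add atoms: propane-1,3-dithiol, SCCCS
Why: Standard Lewis-acid dithioacetalisation of an aryl aldehyde; the aryl silyl ether tolerates catalytic BF3·OEt2 at 0 °C.

Step 5
Reactants: 12 2-[4-(TBSO)phenyl]-1,3-dithiane; 10 (2S,6R)-6-methoxy-2-[4-(TBSO)phenyl]-2H-pyran-3(6H)-one
Product: 15 (2S,5R,6R)-6-methoxy-2-[4-(TBSO)phenyl]-5-{2-[4-(TBSO)phenyl]-1,3-dithian-2-yl}oxan-3-one, via 2-lithiodithiane 13 (not isolated), via lithium enolate 14 (not isolated)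
Conditions: 12, n-BuLi, THF, −78 to −20 °C; DMPU, then 10, −78 °C; AcOH, −78 °C
Reagents that add atoms: none
Why: Michael addition of an aryl-stabilised 2-lithio-1,3-dithiane (acyl anion equivalent) to a cyclic enone, the conjugate addition long used for lignan skeletons; DMPU and the hindered C3 carbonyl favour 1,4-addition, the nucleophile enters axially at C5 anti to the axial C6 methoxy group and hence cis to the C2 aryl group (5R), and enolate 14 is protonated cold before it can equilibrate towards C2.

Step 6
Reactants: 15 (2S,5R,6R)-6-methoxy-2-[4-(TBSO)phenyl]-5-{2-[4-(TBSO)phenyl]-1,3-dithian-2-yl}oxan-3-one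
Product: 16 (2S,5R)-2-[4-(TBSO)phenyl]-5-{2-[4-(TBSO)phenyl]-1,3-dithian-2-yl}oxan-3-one
Conditions: Et3SiH, BF3·OEt2, CH2Cl2, −78 to −30 °C
Reagents that add atoms: none
Why: Ionic hydrogenation of an acetal: BF3·OEt2 ionises C6–OMe and Et3SiH reduces the oxocarbenium ion; the C3 ketone reacts far more slowly and deactivates the benzylic C2–O1 bond towards ionisation, and dithianes, themselves made under BF3 catalysis, are not ionised; no stereocentre is formed.

Step 7
Reactants: 16 (2S,5R)-2-[4-(TBSO)phenyl]-5-{2-[4-(TBSO)phenyl]-1,3-dithian-2-yl}oxan-3-one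
Product: 17 (2R,5R)-3-methylidene-2-[4-(TBSO)phenyl]-5-{2-[4-(TBSO)phenyl]-1,3-dithian-2-yl}oxane
Conditions: Zn, CH2Br2, TiCl4 (reagent preformed in THF), CH2Cl2, 0 °C to rt
Reagents that add atoms: dibromomethane, BrCBr
Why: Takai–Lombardo methylenation; the non-basic gem-dimetallic reagent converts readily enolisable ketones to methylene compounds without epimerisation, which a Wittig ylide would risk at the acidic C2–H (the descriptor at C2 changes only because the priorities change).

Step 8
Reactants: 17 (2R,5R)-3-methylidene-2-[4-(TBSO)phenyl]-5-{2-[4-(TBSO)phenyl]-1,3-dithian-2-yl}oxane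
Product: 18 (2R,5R)-5-[4-(TBSO)benzoyl]-3-methylidene-2-[4-(TBSO)phenyl]oxane
Conditions: MeI, CaCO3, MeCN/H2O (9:1), 40 °C
Reagents that add atoms: water, O
Why: Alkylative hydrolysis of a 1,3-dithiane; S-methylation and hydrolysis of the aryl-stabilised thionium ion release the ketone under buffered, near-neutral conditions that leave the alkene, the silyl ethers and the C5 stereocentre alone.

Step 9
Reactants: 18 (2R,5R)-5-[4-(TBSO)benzoyl]-3-methylidene-2-[4-(TBSO)phenyl]oxane
Product: 19 (2R,5R)-5-[(R)-hydroxy(4-(TBSO)phenyl)methyl]-3-methylidene-2-[4-(TBSO)phenyl]oxane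
Conditions: 1-methyl-3,3-diphenyltetrahydro-1H,3H-pyrrolo[1,2-c][1,3,2]oxazaborole [Me-CBS, 0.5 equiv; whichever enantiomer gives (7R)-19], catecholborane, toluene, −78 to −40 °C
Reagents that add atoms: none
Why: Corey–Bakshi–Shibata reduction of an aryl ketone with catecholborane, which does not hydroborate the alkene at low temperature; with the aryl group as the larger substituent the oxazaborolidine of the appropriate handedness delivers hydride to the Si face, giving the (R)-carbinol at C7 under reagent control.

Step 10
Reactants: 11 4-(TBSO)benzaldehyde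
Product: 20 (E)-tert-butyl[4-(2-iodoethenyl)phenoxy]dimethylsilane
Conditions: CHI3, CrCl2, THF, 0 °C to rt
Reagents that add atoms: iodoform, IC(I)I
Why: Takai olefination; the gem-dichromium species formed from CHI3 and CrCl2 adds to the aldehyde and eliminates to the vinyl iodide, with high E selectivity expected for aryl aldehydes.

Step 11
Reactants: 19 (2R,5R)-5-[(R)-hydroxy(4-(TBSO)phenyl)methyl]-3-methylidene-2-[4-(TBSO)phenyl]oxane; 20 (E)-tert-butyl[4-(2-iodoethenyl)phenoxy]dimethylsilane
Product: 22 (2R,3S,5R)-5-[(R)-hydroxy(4-(TBSO)phenyl)methyl]-2-[4-(TBSO)phenyl]-3-[(E)-3-(4-(TBSO)phenyl)prop-2-enyl]oxane, via alkylborane 21 (not isolated)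
Conditions: 9-BBN (2.5 equiv), THF, 0 °C to rt; then 20, Pd(dppf)Cl2 (5 mol %), AsPh3, aq K3PO4, DMF, rt
Reagents that add atoms: none
Why: Hydroboration followed by B-alkyl Suzuki–Miyaura coupling; allylic 1,3-strain with the exocyclic methylene holds the C2 aryl group axial, so 9-BBN adds from the face opposite to it and to the C5 substituent, placing H at C3 trans and the CH2–B arm cis to both (3S), and the primary alkylborane couples with the vinyl iodide with retention of E geometry. Excess 9-BBN covers the C7 hydroxyl, which is carried as its borinate and freed by the aqueous base.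

Step 12
Reactants: 22 (2R,3S,5R)-5-[(R)-hydroxy(4-(TBSO)phenyl)methyl]-2-[4-(TBSO)phenyl]-3-[(E)-3-(4-(TBSO)phenyl)prop-2-enyl]oxane
Product: 23 4-[(E)-3-{(2R,3S,5R)-5-[(R)-hydroxy(4-hydroxyphenyl)methyl]-2-(4-hydroxyphenyl)oxan-3-yl}prop-1-enyl]phenol (CNP0182155.1)
Conditions: Bu4NF, AcOH, THF, 0 °C to rt
Reagents that add atoms: none
Why: Fluoride cleavage of the three aryl silyl ethers; acetic acid buffers the phenoxides so that the 4-hydroxybenzylic C2–O1 and C7–O bonds and the styrene are not endangered, and no stereocentre is touched.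

## Compound list

1 | (4-bromophenoxy)(tert-butyl)dimethylsilane | CC(C)(C)[Si](C)(C)Oc1ccc(Br)cc1 | starting material
2 | furfural (furan-2-carbaldehyde) | O=Cc1ccco1 | starting material
3 | [4-(TBSO)phenyl]lithium | [Li]c1ccc(O[Si](C)(C)C(C)(C)C)cc1 | intermediate
4 | [4-(TBSO)phenyl]zinc chloride | Cl[Zn]c1ccc(O[Si](C)(C)C(C)(C)C)cc1 | intermediate
5 | butyl[4-(TBSO)phenyl]zinc | CCCC[Zn]c1ccc(O[Si](C)(C)C(C)(C)C)cc1 | intermediate
6 | (S)-[4-(TBSO)phenyl](furan-2-yl)methanol | O[C@H](c1ccco1)c1ccc(O[Si](C)(C)C(C)(C)C)cc1 | intermediate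
7 | (S)-[4-(TBSO)phenyl](2,6-dioxabicyclo[3.1.0]hex-3-en-1-yl)methanol (furan 2,3-epoxide, ring stereocentres undefined) | O[C@H](C12OC1C=CO2)c1ccc(O[Si](C)(C)C(C)(C)C)cc1 | intermediate
8 | (2Z,5S)-5-hydroxy-4-oxo-5-[4-(TBSO)phenyl]pent-2-enal | O[C@H](C(=O)/C=C\C=O)c1ccc(O[Si](C)(C)C(C)(C)C)cc1 | intermediate
9 | (2S)-6-hydroxy-2-[4-(TBSO)phenyl]-2H-pyran-3(6H)-one, anomeric mixture | O=C1C=CC(O)O[C@H]1c1ccc(O[Si](C)(C)C(C)(C)C)cc1 | intermediate
10 | (2S,6R)-6-methoxy-2-[4-(TBSO)phenyl]-2H-pyran-3(6H)-one | O=C1C=C[C@H](OC)O[C@H]1c1ccc(O[Si](C)(C)C(C)(C)C)cc1 | intermediate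
11 | 4-(tert-butyldimethylsilyloxy)benzaldehyde | O=Cc1ccc(O[Si](C)(C)C(C)(C)C)cc1 | starting material
12 | 2-[4-(TBSO)phenyl]-1,3-dithiane | CC(C)(C)[Si](C)(C)Oc1ccc(C2SCCCS2)cc1 | intermediate
13 | 2-lithio-2-[4-(TBSO)phenyl]-1,3-dithiane | [Li]C1(c2ccc(O[Si](C)(C)C(C)(C)C)cc2)SCCCS1 | intermediate
14 | lithium enolate of 15 (C3–O–Li, C3=C4) | [Li]OC1=C[C@@H](C2(c3ccc(O[Si](C)(C)C(C)(C)C)cc3)SCCCS2)[C@H](OC)O[C@H]1c1ccc(O[Si](C)(C)C(C)(C)C)cc1 | intermediate
15 | (2S,5R,6R)-6-methoxy-2-[4-(TBSO)phenyl]-5-{2-[4-(TBSO)phenyl]-1,3-dithian-2-yl}oxan-3-one | O=C1C[C@@H](C2(c3ccc(O[Si](C)(C)C(C)(C)C)cc3)SCCCS2)[C@H](OC)O[C@H]1c1ccc(O[Si](C)(C)C(C)(C)C)cc1 | intermediate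
16 | (2S,5R)-2-[4-(TBSO)phenyl]-5-{2-[4-(TBSO)phenyl]-1,3-dithian-2-yl}oxan-3-one | O=C1C[C@@H](C2(c3ccc(O[Si](C)(C)C(C)(C)C)cc3)SCCCS2)CO[C@H]1c1ccc(O[Si](C)(C)C(C)(C)C)cc1 | intermediate
17 | (2R,5R)-3-methylidene-2-[4-(TBSO)phenyl]-5-{2-[4-(TBSO)phenyl]-1,3-dithian-2-yl}oxane | C=C1C[C@@H](C2(c3ccc(O[Si](C)(C)C(C)(C)C)cc3)SCCCS2)CO[C@H]1c1ccc(O[Si](C)(C)C(C)(C)C)cc1 | intermediate
18 | (2R,5R)-5-[4-(TBSO)benzoyl]-3-methylidene-2-[4-(TBSO)phenyl]oxane | C=C1C[C@@H](C(=O)c2ccc(O[Si](C)(C)C(C)(C)C)cc2)CO[C@H]1c1ccc(O[Si](C)(C)C(C)(C)C)cc1 | intermediate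
19 | (2R,5R)-5-[(R)-hydroxy(4-(TBSO)phenyl)methyl]-3-methylidene-2-[4-(TBSO)phenyl]oxane | C=C1C[C@@H]([C@@H](O)c2ccc(O[Si](C)(C)C(C)(C)C)cc2)CO[C@H]1c1ccc(O[Si](C)(C)C(C)(C)C)cc1 | intermediate
20 | (E)-tert-butyl[4-(2-iodoethenyl)phenoxy]dimethylsilane | CC(C)(C)[Si](C)(C)Oc1ccc(/C=C/I)cc1 | intermediate
21 | B-alkyl-9-BBN adduct of 19 (boron on the C3 methylene, all-cis ring, C7 oxygen as its 9-BBN borinate) | B1(C[C@H]2C[C@@H]([C@@H](OB3C4CCCC3CCC4)c3ccc(O[Si](C)(C)C(C)(C)C)cc3)CO[C@H]2c2ccc(O[Si](C)(C)C(C)(C)C)cc2)C2CCCC1CCC2 | intermediate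
22 | (2R,3S,5R)-5-[(R)-hydroxy(4-(TBSO)phenyl)methyl]-2-[4-(TBSO)phenyl]-3-[(E)-3-(4-(TBSO)phenyl)prop-2-enyl]oxane | CC(C)(C)[Si](C)(C)Oc1ccc(/C=C/C[C@H]2C[C@@H]([C@@H](O)c3ccc(O[Si](C)(C)C(C)(C)C)cc3)CO[C@H]2c2ccc(O[Si](C)(C)C(C)(C)C)cc2)cc1 | intermediate
23 | 4-[(E)-3-{(2R,3S,5R)-5-[(R)-hydroxy(4-hydroxyphenyl)methyl]-2-(4-hydroxyphenyl)oxan-3-yl}prop-1-enyl]phenol | Oc1ccc(/C=C/C[C@H]2C[C@@H]([C@@H](O)c3ccc(O)cc3)CO[C@H]2c2ccc(O)cc2)cc1 | target

## Step count and least certain steps

Total: 12 steps. Longest linear sequence: 10 steps (1, 2, 3, 5, 6, 7, 8, 9, 11, 12); steps 4 and 10 are one-step branches from 11.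

**Step 2 (key step).** The likeliest failure is ionisation of the carbinol C–O bond, which is doubly activated by furyl and 4-silyloxyphenyl and would give racemisation or ether formation. Over-oxidation of the enedione before it closes is also possible. Fallback, from 6: sensitised photooxygenation (O2, tetraphenylporphyrin, visible light, CH2Cl2/MeOH, −78 °C) adds singlet oxygen across the furan to give the furan endoperoxide F1. Reduction in the same flask with Me2S gives enedione 8, which closes to 9. The O1–C6 bond and the ring are formed as before, but the oxidant is neutral and indifferent to the arene. The route is rejoined at 9.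

**Step 5.** The basic dithiane anion may take a proton from C2 (or C6) faster than it adds, which would epimerise C2 or expel methoxide; 1,2-addition is a lesser concern. Fallback, from 10 and 11: photocatalytic hydroacylation with (n-Bu4N)4W10O32 (MeCN, 365 nm) generates the aroyl radical from 11, which should add to C5 anti to the methoxy group under neutral conditions to give the diketone acetal F2. Et3SiH/BF3·OEt2 then gives the diketone F3. Takai–Lombardo methylenation, expected to prefer the more electrophilic ring ketone over the donor-substituted aryl ketone, rejoins the route at 18.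

**Step 11.** Face selection in the hydroboration may be incomplete, and transmetalation of the β-branched alkylborane may be slow enough for protodeboronation to compete. The aqueous base may also remove aryl silyl groups, which is harmless for step 12 but complicates purification. Fallback, from 19: silylation (TBSOTf, 2,6-lutidine) gives the C7 silyl ether F4. Treatment with 9-BBN and then NaBO3·4H2O gives the primary alcohol F5, at which stage any C3 epimer can be removed. I2, PPh3 and imidazole give the primary iodide F6. Zinc insertion (Zn, LiCl, THF) gives the alkylzinc iodide F7, which is not isolated, and anhydrous Negishi coupling with 20 and Pd(PPh3)4 gives the tetrasilyl ether F8. Bu4NF/AcOH removes all four silyl groups and rejoins the route at 23.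

**Step 9.** Reagent control may be insufficient: the α-branched ring carbon competes with the aryl group for the role of larger substituent, and the electron-rich ketone reacts slowly, so substrate bias can erode selectivity. Fallback, from 18: Luche reduction (NaBH4, CeCl3·7H2O, MeOH, −40 °C) gives 19 together with the C7 epimer F9. The two are separated, and F9 is re-oxidised with Dess–Martin periodinane/NaHCO3 to 18 and recycled. The route is rejoined at 19.

**Step 1.** Enantiomeric purity may be eroded by background addition of lithium-containing aryl species, and later by acid-catalysed ionisation of 6 on silica (base-washed silica and immediate use are advisable). Fallback, from 1: aryllithium 3 is acylated with N-methoxy-N-methylfuran-2-carboxamide to give the diaryl ketone F10. Asymmetric transfer hydrogenation with RuCl(p-cymene)(TsDPEN) in HCO2H/Et3N then gives the carbinol, the catalyst antipode being chosen once the configuration of the product has been assigned. The route is rejoined at 6.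

## Further compounds

F1 | step 2 | (S)-[4-(TBSO)phenyl](2,3,7-trioxabicyclo[2.2.1]hept-5-en-1-yl)methanol (furan endoperoxide) | O[C@H](C12OOC(C=C1)O2)c1ccc(O[Si](C)(C)C(C)(C)C)cc1
F2 | step 5 | (2S,5R,6R)-5-[4-(TBSO)benzoyl]-6-methoxy-2-[4-(TBSO)phenyl]oxan-3-one | O=C1C[C@@H](C(=O)c2ccc(O[Si](C)(C)C(C)(C)C)cc2)[C@H](OC)O[C@H]1c1ccc(O[Si](C)(C)C(C)(C)C)cc1
F3 | step 5 | (2S,5R)-5-[4-(TBSO)benzoyl]-2-[4-(TBSO)phenyl]oxan-3-one | O=C1C[C@@H](C(=O)c2ccc(O[Si](C)(C)C(C)(C)C)cc2)CO[C@H]1c1ccc(O[Si](C)(C)C(C)(C)C)cc1
F4 | step 11 | C7 tert-butyldimethylsilyl ether of 19 | C=C1C[C@@H]([C@@H](O[Si](C)(C)C(C)(C)C)c2ccc(O[Si](C)(C)C(C)(C)C)cc2)CO[C@H]1c1ccc(O[Si](C)(C)C(C)(C)C)cc1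
F5 | step 11 | all-cis 3-(hydroxymethyl)oxane from F4 | OC[C@H]1C[C@@H]([C@@H](O[Si](C)(C)C(C)(C)C)c2ccc(O[Si](C)(C)C(C)(C)C)cc2)CO[C@H]1c1ccc(O[Si](C)(C)C(C)(C)C)cc1
F6 | step 11 | all-cis 3-(iodomethyl)oxane from F5 | IC[C@H]1C[C@@H]([C@@H](O[Si](C)(C)C(C)(C)C)c2ccc(O[Si](C)(C)C(C)(C)C)cc2)CO[C@H]1c1ccc(O[Si](C)(C)C(C)(C)C)cc1
F7 | step 11 | alkylzinc iodide from F6 | I[Zn]C[C@H]1C[C@@H]([C@@H](O[Si](C)(C)C(C)(C)C)c2ccc(O[Si](C)(C)C(C)(C)C)cc2)CO[C@H]1c1ccc(O[Si](C)(C)C(C)(C)C)cc1
F8 | step 11 | C7 tert-butyldimethylsilyl ether of 22 | CC(C)(C)[Si](C)(C)Oc1ccc(/C=C/C[C@H]2C[C@@H]([C@@H](O[Si](C)(C)C(C)(C)C)c3ccc(O[Si](C)(C)C(C)(C)C)cc3)CO[C@H]2c2ccc(O[Si](C)(C)C(C)(C)C)cc2)cc1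
F9 | step 9 | C7 epimer of 19, (S)-carbinol | C=C1C[C@@H]([C@H](O)c2ccc(O[Si](C)(C)C(C)(C)C)cc2)CO[C@H]1c1ccc(O[Si](C)(C)C(C)(C)C)cc1
F10 | step 1 | [4-(TBSO)phenyl](furan-2-yl)methanone | O=C(c1ccco1)c1ccc(O[Si](C)(C)C(C)(C)C)cc1
A1 | alternative 1 | 1,5-bis[(R)-4-benzyl-2-oxooxazolidin-3-yl]pentane-1,5-dione | O=C(CCCC(=O)N1[C@H](Cc2ccccc2)COC1=O)N1[C@H](Cc2ccccc2)COC1=O
A2 | alternative 1 | C2-symmetric bis-anti-aldol adduct | O=C(N1[C@H](Cc2ccccc2)COC1=O)[C@H]([C@@H](O)c1ccc(O[Si](C)(C)C(C)(C)C)cc1)C[C@@H]([C@@H](O)c1ccc(O[Si](C)(C)C(C)(C)C)cc1)C(=O)N1[C@H](Cc2ccccc2)COC1=O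
A3 | alternative 2 | (R)-[4-(pivaloyloxy)phenyl][(S)-cyclohex-3-en-1-yl]methanol | O[C@@H](c1ccc(OC(=O)C(C)(C)C)cc1)[C@@H]1CC=CCC1
A4 | alternative 2 | formaldehyde | C=O
A5 | alternative 2 | 2-[4-(pivaloyloxy)phenyl]-3-oxabicyclo[3.3.1]non-6-ene | C1=CC[C@H]2C[C@@H]1CO[C@H]2c1ccc(OC(=O)C(C)(C)C)cc1
A6 | alternative 2 | all-cis 5-formyl-3-(2-oxoethyl)-2-[4-(pivaloyloxy)phenyl]oxane | O=CC[C@H]1C[C@@H](C=O)CO[C@H]1c1ccc(OC(=O)C(C)(C)C)cc1
A7 | alternative 3 | 2-{[4-(TBSO)phenyl](tert-butyldimethylsilyloxy)methyl}prop-2-enal, C7 as in the target | O=CC(=C)[C@@H](O[Si](C)(C)C(C)(C)C)c1ccc(O[Si](C)(C)C(C)(C)C)cc1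
A8 | alternative 3 | (Z)-4-[4-(TBSO)phenyl]but-3-en-1-yl pivalate | CC(C)(C)C(=O)OCC/C=C\c1ccc(O[Si](C)(C)C(C)(C)C)cc1
A9 | alternative 3 | cis-2-aryl-3-(2-pivaloyloxyethyl)-5-[aryl(silyloxy)methyl]-3,4-dihydro-2H-pyran | CC(C)(C)C(=O)OCC[C@H]2CC([C@@H](O[Si](C)(C)C(C)(C)C)c3ccc(O[Si](C)(C)C(C)(C)C)cc3)=CO[C@H]2c2ccc(O[Si](C)(C)C(C)(C)C)cc2
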